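**Retrosynthetic overview**
1. The cyclohexadiene ring is closed last by ring-closing metathesis at C4=C5: the C4 ester is methylenated (its OMe becomes the 4-methoxy group) and joined to a vinyl group on C6. C6–C7 and both of their stereocentres come from a reagent-controlled syn aldol of the C7 ketone with acrolein; the ketone chain is attached by lateral acylation of the C7 methyl group.
2. The strategy rests on the tetrasubstituted enol ether C3a=C7a (benzofuran numbering), which carries O1, C7 and C4: it is an internal alkyne that has gained an alkoxy oxygen and a carbonyl carbon. O1–C7a and C3a–C4 are formed together by 5-endo-dig alkoxypalladation–methoxycarbonylation of an anti homopropargylic alcohol.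
3. That alcohol comes from propynylalane opening (inversion at the benzylic carbon) of an aryl cis-epoxide, reached by Sonogashira coupling, cis-semihydrogenation and asymmetric epoxidation from 4-bromo-2-iodophenol and 2-methylbut-3-yn-2-ol.
4. Ring order: arene (bought), dihydrofuran (step 7), cyclohexadiene (step 13); the aryl bromide is turned into the methyl ester in step 14.

Key step: step 7

Remark: (−)-Ipc2BOTf is assumed to direct its Z-enol borinate to the si face of acrolein, as in its ethyl ketone aldols (the antipodal reagent would be taken otherwise), and Weinreb amide 13 is taken as purchasable.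

**Step 1**
Reactants: 1 4-bromo-2-iodophenol
Product: 2 (4-bromo-2-iodophenoxy)(tert-butyl)dimethylsilane
Conditions: TBSCl, imidazole, DMF, rt
Reagents that add atoms: tert-butyldimethylsilyl chloride, CC(C)(C)[Si](C)(C)Cl
Why: Standard O-silylation of a phenol, which stops the later ortho-alkynylphenol from closing to a benzofuran.

**Step 2**
Reactants: 2 (4-bromo-2-iodophenoxy)(tert-butyl)dimethylsilane; 3 2-methylbut-3-yn-2-ol
Product: 4 4-[5-bromo-2-(tert-butyldimethylsilyloxy)phenyl]-2-methylbut-3-yn-2-ol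
Conditions: PdCl2(PPh3)2 (2 mol %), CuI (4 mol %), Et3N, THF, rt
Reagents that add atoms: none
Why: Sonogashira coupling, in which the C–I bond should react far faster than the C–Br bond at room temperature.

**Step 3**
Reactants: 4 4-[5-bromo-2-(tert-butyldimethylsilyloxy)phenyl]-2-methylbut-3-yn-2-ol
Product: 5 {4-bromo-2-[3-methyl-3-(triethylsilyloxy)but-1-ynyl]phenoxy}(tert-butyl)dimethylsilane
Conditions: TESOTf, 2,6-lutidine, CH2Cl2, 0 °C
Reagents that add atoms: triethylsilyl triflate, CC[Si](CC)(CC)OS(=O)(=O)C(F)(F)F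
Why: Silyl triflate silylation of the tertiary alcohol, which must stay blocked so that it cannot attack the alkyne in a 5-exo mode in step 7.

**Step 4**
Reactants: 5 {4-bromo-2-[3-methyl-3-(triethylsilyloxy)but-1-ynyl]phenoxy}(tert-butyl)dimethylsilane
Product: 6 {4-bromo-2-[(Z)-3-methyl-3-(triethylsilyloxy)but-1-enyl]phenoxy}(tert-butyl)dimethylsilane
Conditions: H2 (1 atm), Pd/CaCO3 poisoned with Pb(OAc)2 (Lindlar catalyst), quinoline, EtOAc, rt
Reagents that add atoms: none
Why: Lindlar semihydrogenation adds hydrogen syn to give the Z-alkene and should leave the aryl bromide untouched.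

**Step 5**
Reactants: 6 {4-bromo-2-[(Z)-3-methyl-3-(triethylsilyloxy)but-1-enyl]phenoxy}(tert-butyl)dimethylsilane
Product: 7 (2R,3R)-2-[5-bromo-2-(tert-butyldimethylsilyloxy)phenyl]-3-[2-(triethylsilyloxy)propan-2-yl]oxirane (cis)
Conditions: (R,R)-N,N′-bis(3,5-di-tert-butylsalicylidene)-1,2-cyclohexanediaminomanganese chloride (5 mol %), m-CPBA, N-methylmorpholine N-oxide, CH2Cl2, −78 °C
Reagents that add atoms: 3-chloroperoxybenzoic acid, OOC(=O)c1cccc(Cl)c1
Why: Jacobsen epoxidation of a cis-disubstituted aryl alkene, where the (R,R) catalyst should give the (2R,3R) cis-epoxide by analogy with 2,2-dimethylchromene (the cyclic counterpart of 6) and the low temperature should limit cis-to-trans leakage.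

**Step 6**
Reactants: 7 (2R,3R)-cis-epoxide; 8 propyne
Product: 11 (3R,4S)-4-[5-bromo-2-(tert-butyldimethylsilyloxy)phenyl]-2-methyl-2-(triethylsilyloxy)hept-5-yn-3-ol, via prop-1-ynyllithium 9 (not isolated), via diethyl(prop-1-ynyl)alane 10 (not isolated)
Conditions: propyne, n-BuLi, toluene, −78 to 0 °C; Et2AlCl, 0 °C; then 7, toluene, 0 °C to rt; aq. KNa tartrate
Reagents that add atoms: none
Why: Alkynylalane opening of an epoxide, in which aluminium activates the oxygen and the alkynyl group should enter at the benzylic carbon with inversion (the other carbon is shielded by the adjacent quaternary centre), so the benzylic centre becomes S and the carbinol centre keeps its R configuration.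

**Step 7**
Reactants: 11 (3R,4S)-4-[5-bromo-2-(tert-butyldimethylsilyloxy)phenyl]-2-methyl-2-(triethylsilyloxy)hept-5-yn-3-ol
Product: 12 methyl (4R,5R)-4-[5-bromo-2-(tert-butyldimethylsilyloxy)phenyl]-2-methyl-5-[2-(triethylsilyloxy)propan-2-yl]-4,5-dihydrofuran-3-carboxylate (trans)
Conditions: PdCl2(MeCN)2 (10 mol %), p-benzoquinone (1.5 equiv), CO (1 atm), MeOH, 0 °C to rt
Reagents that add atoms: carbon monoxide, [C-]#[O+]; methanol, CO
Why: Divalent palladium coordinates the internal alkyne and the free secondary hydroxyl (the future O1) attacks the distal alkyne carbon anti to the metal, giving a vinylpalladium species at C3a that inserts CO and is cleaved by methanol to the ester, while benzoquinone returns zerovalent palladium to the divalent state. The closest known reaction type is the oxidative heterocyclisation–alkoxycarbonylation of alkynols and 2-alkynylphenols, including the 5-endo closure of 3-yne-1,2-diols to furan-3-carboxylates. The dihydrofuran closes in the 5-endo-dig mode, the only alternative for this hydroxyl being a 4-exo closure that the linear alkyne excludes. No stereocentre is created: the trans C2/C3 relation of the ring is carried over unchanged from the (3R,4S) arrangement of 11. The step needs oxypalladation by the secondary hydroxyl to outrun three competitors: attack by the tertiary oxygen (blocked as its TES ether), formation of an alkoxycarbonylpalladium species that would lead to a lactone (disfavoured by the base-free medium), and insertion into the aryl C–Br bond (avoided because the quinone keeps the metal divalent).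

**Step 8**
Reactants: 12 methyl (4R,5R)-dihydrofuran-3-carboxylate; 13 N-methoxy-N-methyl-3-phenylpropanamide
Product: 15 methyl (4R,5R)-4-[5-bromo-2-(tert-butyldimethylsilyloxy)phenyl]-2-(2-oxo-4-phenylbutyl)-5-[2-(triethylsilyloxy)propan-2-yl]-4,5-dihydrofuran-3-carboxylate, via lithium dienolate 14 (not isolated)
Conditions: LDA (1.2 equiv), THF, −78 °C; then 13, −78 to −40 °C; AcOH quench at −78 °C
Reagents that add atoms: none
Why: Lateral (gamma) deprotonation of the 2-methyl group of a beta-alkoxy acrylate and Weinreb acylation of the dienolate at its terminal carbon, where the chelated adduct should hold until the cold acidic quench and so prevent over-addition and pyranone formation.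

**Step 9**
Reactants: 15 ketone; 16 acrolein
Product: 18 methyl (4R,5R)-4-[5-bromo-2-(tert-butyldimethylsilyloxy)phenyl]-2-[(3R,4R)-3-hydroxy-5-oxo-7-phenylhept-1-en-4-yl]-5-[2-(triethylsilyloxy)propan-2-yl]-4,5-dihydrofuran-3-carboxylate, via boron Z-enolate 17 (not isolated)
Conditions: (−)-Ipc2BOTf, i-Pr2NEt, CH2Cl2, −78 °C; acrolein, −78 to −25 °C; pH 7 buffer, MeOH, H2O2, 0 °C
Reagents that add atoms: none
Why: Paterson boron aldol, in which the ketone should enolise towards its more acidic CH2 (the future C7) as the Z-enol borinate and add through a Zimmerman–Traxler chair to give the syn adduct (later the 6,7-cis pair), with the isopinocampheyl groups choosing the aldehyde face so that C6 and C7 are set as R,R independently of the remote ring stereocentres.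

**Step 10**
Reactants: 18 syn aldol
Product: 19 the C6 triethylsilyl ether of 18 (side chain (3R,4R)-5-oxo-7-phenyl-3-(triethylsilyloxy)hept-1-en-4-yl)
Conditions: TESOTf, 2,6-lutidine, CH2Cl2, −78 °C
Reagents that add atoms: triethylsilyl triflate, CC[Si](CC)(CC)OS(=O)(=O)C(F)(F)F
Why: Fast low-temperature silylation of the aldol hydroxyl, which removes the risk of retro-aldol cleavage and of lactonisation onto the neighbouring ester.

**Step 11**
Reactants: 19 beta-silyloxy ketone
Product: 20 the corresponding side-chain alcohol (side chain (3R,4R)-5-hydroxy-7-phenyl-3-(triethylsilyloxy)hept-1-en-4-yl, both epimers at the new carbinol carbon)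
Conditions: NaBH4, CeCl3·7H2O, MeOH, −40 °C
Reagents that add atoms: none
Why: Luche-type carbonyl reduction that masks the ketone before the titanium step; the cold, weakly acidic medium should keep the new hydroxyl from lactonising onto the ester, and the uncontrolled carbinol centre is removed again in step 15.

**Step 12**
Reactants: 20 hydroxy ester
Product: 21 the 2-methoxydiene in which the ester C=O of 20 has become C(OMe)=CH2
Conditions: Cp2TiMe2 (5 equiv), toluene, 70 °C, dark
Reagents that add atoms: dimethyltitanocene, C[Ti](C)(C1C=CC=C1)C1C=CC=C1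
Why: Petasis methylenation of the ester carbonyl through titanocene methylidene, which keeps the methoxy group on C4; the free hydroxyl should only cost one equivalent of reagent as its titanocene alkoxide, and the silyl ethers, aryl bromide and vinyl group should be inert.

**Step 13**
Reactants: 21 methoxydiene
Product: 22 (2R,3R,6R,7R)-3-[5-bromo-2-(tert-butyldimethylsilyloxy)phenyl]-7-(1-hydroxy-3-phenylpropyl)-4-methoxy-6-(triethylsilyloxy)-2-[2-(triethylsilyloxy)propan-2-yl]-2,3,6,7-tetrahydro-1-benzofuran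
Conditions: RuCl2(=CHPh)(PCy3)(H2IMes) (second-generation Grubbs catalyst, 10 mol %), toluene, 70 °C
Reagents that add atoms: none
Why: Ring-closing metathesis between the C6 vinyl group and the 1,1-disubstituted enol ether closes the six-membered ring at C4=C5 with loss of ethene; the tetrasubstituted C3a=C7a bond cannot compete and no stereocentre is touched.

**Step 14**
Reactants: 22 aryl bromide
Product: 23 methyl 4-(tert-butyldimethylsilyloxy)-3-[(2R,3R,6R,7R)-7-(1-hydroxy-3-phenylpropyl)-4-methoxy-6-(triethylsilyloxy)-2-[2-(triethylsilyloxy)propan-2-yl]-2,3,6,7-tetrahydro-1-benzofuran-3-yl]benzoate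
Conditions: Pd(OAc)2 (5 mol %), Xantphos (10 mol %), CO (1 atm), MeOH, Et3N, toluene, 70 °C
Reagents that add atoms: carbon monoxide, [C-]#[O+]; methanol, CO
Why: Palladium-catalysed methoxycarbonylation of the aryl bromide, placed after the titanium step (a benzoate would be methylenated) and before the ketone is restored (the beta-silyloxy ketone would not tolerate warm amine).

**Step 15**
Reactants: 23 side-chain alcohol
Product: 24 methyl 4-(tert-butyldimethylsilyloxy)-3-[(2R,3R,6R,7R)-4-methoxy-7-(3-phenylpropanoyl)-6-(triethylsilyloxy)-2-[2-(triethylsilyloxy)propan-2-yl]-2,3,6,7-tetrahydro-1-benzofuran-3-yl]benzoate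
Conditions: Dess–Martin periodinane, NaHCO3, CH2Cl2, 0 °C
Reagents that add atoms: none
Why: Buffered Dess–Martin oxidation returns the ketone and merges both carbinol epimers under conditions mild enough for the dienol ether and for the C7 centre next to the new carbonyl.

**Step 16**
Reactants: 24 tris-silyl ether
Product: 25 methyl 4-hydroxy-3-[(2R,3R,6R,7R)-6-hydroxy-2-(2-hydroxypropan-2-yl)-4-methoxy-7-(3-phenylpropanoyl)-2,3,6,7-tetrahydro-1-benzofuran-3-yl]benzoate (CNP0080427.3)
Conditions: TBAF, AcOH (1:1), THF, 0 °C to rt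
Reagents that add atoms: none
Why: Fluoride desilylation buffered with acetic acid should remove the aryl TBS and both TES groups while staying close to neutral, since acid or free base would dehydrate the beta-hydroxy ketone to the aromatic benzofuran.

**Compound list**
1 | 4-bromo-2-iodophenol | Oc1ccc(Br)cc1I | starting material
2 | (4-bromo-2-iodophenoxy)(tert-butyl)dimethylsilane | CC(C)(C)[Si](C)(C)Oc1ccc(Br)cc1I | intermediate
3 | 2-methylbut-3-yn-2-ol | CC(C)(O)C#C | starting material
4 | 4-[5-bromo-2-(tert-butyldimethylsilyloxy)phenyl]-2-methylbut-3-yn-2-ol | CC(C)(O)C#Cc1cc(Br)ccc1O[Si](C)(C)C(C)(C)C | intermediate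
5 | {4-bromo-2-[3-methyl-3-(triethylsilyloxy)but-1-ynyl]phenoxy}(tert-butyl)dimethylsilane | CC[Si](CC)(CC)OC(C)(C)C#Cc1cc(Br)ccc1O[Si](C)(C)C(C)(C)C | intermediate
6 | {4-bromo-2-[(Z)-3-methyl-3-(triethylsilyloxy)but-1-enyl]phenoxy}(tert-butyl)dimethylsilane | CC[Si](CC)(CC)OC(C)(C)/C=C\c1cc(Br)ccc1O[Si](C)(C)C(C)(C)C | intermediate
7 | (2R,3R)-2-[5-bromo-2-(tert-butyldimethylsilyloxy)phenyl]-3-[2-(triethylsilyloxy)propan-2-yl]oxirane | CC[Si](CC)(CC)OC(C)(C)[C@@H]1O[C@@H]1c1cc(Br)ccc1O[Si](C)(C)C(C)(C)C | intermediate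
8 | propyne | CC#C | starting material
9 | prop-1-ynyllithium | [Li]C#CC | intermediate (not isolated)
10 | diethyl(prop-1-ynyl)alane | CC[Al](CC)C#CC | intermediate (not isolated)
11 | (3R,4S)-4-[5-bromo-2-(tert-butyldimethylsilyloxy)phenyl]-2-methyl-2-(triethylsilyloxy)hept-5-yn-3-ol | Brc1ccc(O[Si](C)(C)C(C)(C)C)c([C@H](C#CC)[C@@H](O)C(C)(C)O[Si](CC)(CC)CC)c1 | intermediate
12 | methyl (4R,5R)-4-[5-bromo-2-(tert-butyldimethylsilyloxy)phenyl]-2-methyl-5-[2-(triethylsilyloxy)propan-2-yl]-4,5-dihydrofuran-3-carboxylate | Brc1ccc(O[Si](C)(C)C(C)(C)C)c([C@@H]2C(C(=O)OC)=C(C)O[C@H]2C(C)(C)O[Si](CC)(CC)CC)c1 | intermediate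
13 | N-methoxy-N-methyl-3-phenylpropanamide | CON(C)C(=O)CCc1ccccc1 | starting material
14 | lithium dienolate of 12 (2-methylene ketene acetal) | Brc1ccc(O[Si](C)(C)C(C)(C)C)c([C@@H]2C(=C(OC)O[Li])C(=C)O[C@H]2C(C)(C)O[Si](CC)(CC)CC)c1 | intermediate (not isolated)
15 | methyl (4R,5R)-4-[5-bromo-2-(tert-butyldimethylsilyloxy)phenyl]-2-(2-oxo-4-phenylbutyl)-5-[2-(triethylsilyloxy)propan-2-yl]-4,5-dihydrofuran-3-carboxylate | Brc1ccc(O[Si](C)(C)C(C)(C)C)c([C@@H]2C(C(=O)OC)=C(CC(=O)CCc3ccccc3)O[C@H]2C(C)(C)O[Si](CC)(CC)CC)c1 | intermediate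
16 | acrolein | C=CC=O | starting material
17 | Z-enol diisopinocampheylborinate of 15 | Brc1ccc(O[Si](C)(C)C(C)(C)C)c([C@@H]2C(C(=O)OC)=C(/C=C(\OB([C@@H]3C[C@@H]4C[C@H]([C@H]3C)C4(C)C)[C@@H]3C[C@@H]4C[C@H]([C@H]3C)C4(C)C)CCc3ccccc3)O[C@H]2C(C)(C)O[Si](CC)(CC)CC)c1 | intermediate (not isolated)
18 | methyl (4R,5R)-4-[5-bromo-2-(tert-butyldimethylsilyloxy)phenyl]-2-[(3R,4R)-3-hydroxy-5-oxo-7-phenylhept-1-en-4-yl]-5-[2-(triethylsilyloxy)propan-2-yl]-4,5-dihydrofuran-3-carboxylate | Brc1ccc(O[Si](C)(C)C(C)(C)C)c([C@@H]2C(C(=O)OC)=C([C@H](C(=O)CCc3ccccc3)[C@H](O)C=C)O[C@H]2C(C)(C)O[Si](CC)(CC)CC)c1 | intermediate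
19 | methyl (4R,5R)-4-[5-bromo-2-(tert-butyldimethylsilyloxy)phenyl]-2-[(3R,4R)-5-oxo-7-phenyl-3-(triethylsilyloxy)hept-1-en-4-yl]-5-[2-(triethylsilyloxy)propan-2-yl]-4,5-dihydrofuran-3-carboxylate | Brc1ccc(O[Si](C)(C)C(C)(C)C)c([C@@H]2C(C(=O)OC)=C([C@H](C(=O)CCc3ccccc3)[C@H](O[Si](CC)(CC)CC)C=C)O[C@H]2C(C)(C)O[Si](CC)(CC)CC)c1 | intermediate
20 | methyl (4R,5R)-4-[5-bromo-2-(tert-butyldimethylsilyloxy)phenyl]-2-[(3R,4R)-5-hydroxy-7-phenyl-3-(triethylsilyloxy)hept-1-en-4-yl]-5-[2-(triethylsilyloxy)propan-2-yl]-4,5-dihydrofuran-3-carboxylate (both C5 carbinol epimers) | Brc1ccc(O[Si](C)(C)C(C)(C)C)c([C@@H]2C(C(=O)OC)=C([C@H](C(O)CCc3ccccc3)[C@H](O[Si](CC)(CC)CC)C=C)O[C@H]2C(C)(C)O[Si](CC)(CC)CC)c1 | intermediate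
21 | (2R,3R)-3-[5-bromo-2-(tert-butyldimethylsilyloxy)phenyl]-5-[(3R,4R)-5-hydroxy-7-phenyl-3-(triethylsilyloxy)hept-1-en-4-yl]-4-(1-methoxyethenyl)-2-[2-(triethylsilyloxy)propan-2-yl]-2,3-dihydrofuran (both carbinol epimers) | Brc1ccc(O[Si](C)(C)C(C)(C)C)c([C@@H]2C(C(=C)OC)=C([C@H](C(O)CCc3ccccc3)[C@H](O[Si](CC)(CC)CC)C=C)O[C@H]2C(C)(C)O[Si](CC)(CC)CC)c1 | intermediate
22 | (2R,3R,6R,7R)-3-[5-bromo-2-(tert-butyldimethylsilyloxy)phenyl]-7-(1-hydroxy-3-phenylpropyl)-4-methoxy-6-(triethylsilyloxy)-2-[2-(triethylsilyloxy)propan-2-yl]-2,3,6,7-tetrahydro-1-benzofuran (both carbinol epimers) | Brc1ccc(O[Si](C)(C)C(C)(C)C)c([C@@H]2C3=C(O[C@H]2C(C)(C)O[Si](CC)(CC)CC)[C@H](C(O)CCc4ccccc4)[C@H](O[Si](CC)(CC)CC)C=C3OC)c1 | intermediate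
23 | methyl 4-(tert-butyldimethylsilyloxy)-3-[(2R,3R,6R,7R)-7-(1-hydroxy-3-phenylpropyl)-4-methoxy-6-(triethylsilyloxy)-2-[2-(triethylsilyloxy)propan-2-yl]-2,3,6,7-tetrahydro-1-benzofuran-3-yl]benzoate (both carbinol epimers) | COC(=O)c1ccc(O[Si](C)(C)C(C)(C)C)c([C@@H]2C3=C(O[C@H]2C(C)(C)O[Si](CC)(CC)CC)[C@H](C(O)CCc4ccccc4)[C@H](O[Si](CC)(CC)CC)C=C3OC)c1 | intermediate
24 | methyl 4-(tert-butyldimethylsilyloxy)-3-[(2R,3R,6R,7R)-4-methoxy-7-(3-phenylpropanoyl)-6-(triethylsilyloxy)-2-[2-(triethylsilyloxy)propan-2-yl]-2,3,6,7-tetrahydro-1-benzofuran-3-yl]benzoate | COC(=O)c1ccc(O[Si](C)(C)C(C)(C)C)c([C@@H]2C3=C(O[C@H]2C(C)(C)O[Si](CC)(CC)CC)[C@H](C(=O)CCc4ccccc4)[C@H](O[Si](CC)(CC)CC)C=C3OC)c1 | intermediate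
25 | methyl 4-hydroxy-3-[(2R,3R,6R,7R)-6-hydroxy-2-(2-hydroxypropan-2-yl)-4-methoxy-7-(3-phenylpropanoyl)-2,3,6,7-tetrahydro-1-benzofuran-3-yl]benzoate | COC(=O)c1ccc(O)c([C@@H]2C3=C(O[C@H]2C(C)(C)O)[C@H](C(=O)CCc2ccccc2)[C@H](O)C=C3OC)c1 | target

**Step count and risks**
Total steps: 16. Longest linear sequence: 16 steps (1 to 25).

Most likely to fail, step 7: the secondary hydroxyl may first form an alkoxycarbonylpalladium species that adds syn across the alkyne, or methanol may attack the activated alkyne, so that carbonylation products other than the 5-endo enol ether ester result. The fallback sets out from 11 and returns at 12. Compound 11 is closed by 5-endo-dig iodoetherification (I2, NaHCO3, MeCN, 0 °C) to (2R,3S)-3-[5-bromo-2-(tert-butyldimethylsilyloxy)phenyl]-4-iodo-5-methyl-2-[2-(triethylsilyloxy)propan-2-yl]-2,3-dihydrofuran F1. The vinyl iodide is then methoxycarbonylated (PdCl2(PPh3)2, CO 1 atm, MeOH, Et3N, DMF, 50 °C), where the C–I bond should react with zerovalent palladium well before the aryl C–Br bond.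

Second, step 9: facial control by the isopinocampheyl groups may be poor for a ketone whose alpha substituent is a bulky alkoxyvinyl group, and the aldolate may revert or lactonise. The fallback sets out from 12 and returns at 19, replacing reagent control by an auxiliary. Lateral lithiation of 12 (LDA, THF, −78 °C) and trapping with CO2 gives the half-acid 2-[(4R,5R)-4-aryl-3-(methoxycarbonyl)-5-[2-(triethylsilyloxy)propan-2-yl]-4,5-dihydrofuran-2-yl]acetic acid F2. Its mixed pivalic anhydride (PivCl, Et3N) is acylated onto lithiated (S)-4-benzyl-2-oxazolidinone to give the N-acyl oxazolidinone F3. An Evans syn aldol (Bu2BOTf, i-Pr2NEt, then acrolein, CH2Cl2, −78 to 0 °C) gives the (6R,7R)-configured imide aldol F4. Transamidation (AlMe3, MeNHOMe·HCl, CH2Cl2, 0 °C) gives the beta-hydroxy Weinreb amide F5, and silylation (TESOTf, 2,6-lutidine) gives its TES ether F6. Addition of 2-phenylethylmagnesium bromide (THF, −20 °C) then gives ketone 19.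

Third, step 12: the hindered, push–pull deactivated ester may be methylenated slowly while the titanocene alkoxide of the side-chain hydroxyl lactonises onto it. The fallback sets out from 20 and returns at 22, bypassing 21. The hydroxyl is capped (TMSCl, imidazole, CH2Cl2) as the trimethylsilyl ether of 20 F7. An olefinic ester cyclisation with the reduced titanium ethylidene reagent (TiCl4, TMEDA, Zn, PbCl2, CH3CHBr2, THF, 65 °C) then forms the ring in one flask, giving the trimethylsilyl ether of 22 F8. Brief methanolysis (K2CO3, MeOH, 0 °C) releases 22.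

**Further compounds**
F1 | step 7 | (2R,3S)-3-[5-bromo-2-(tert-butyldimethylsilyloxy)phenyl]-4-iodo-5-methyl-2-[2-(triethylsilyloxy)propan-2-yl]-2,3-dihydrofuran | Brc1ccc(O[Si](C)(C)C(C)(C)C)c([C@@H]2C(I)=C(C)O[C@H]2C(C)(C)O[Si](CC)(CC)CC)c1
F2 | step 9 | 2-[(4R,5R)-4-[5-bromo-2-(tert-butyldimethylsilyloxy)phenyl]-3-(methoxycarbonyl)-5-[2-(triethylsilyloxy)propan-2-yl]-4,5-dihydrofuran-2-yl]acetic acid | Brc1ccc(O[Si](C)(C)C(C)(C)C)c([C@@H]2C(C(=O)OC)=C(CC(=O)O)O[C@H]2C(C)(C)O[Si](CC)(CC)CC)c1
F3 | step 9 | N-acyl (S)-4-benzyl-2-oxazolidinone of F2 | Brc1ccc(O[Si](C)(C)C(C)(C)C)c([C@@H]2C(C(=O)OC)=C(CC(=O)N3[C@@H](Cc4ccccc4)COC3=O)O[C@H]2C(C)(C)O[Si](CC)(CC)CC)c1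
F4 | step 9 | Evans syn aldol of F3 with acrolein (carbinol R, alpha carbon R) | Brc1ccc(O[Si](C)(C)C(C)(C)C)c([C@@H]2C(C(=O)OC)=C([C@H](C(=O)N3[C@@H](Cc4ccccc4)COC3=O)[C@H](O)C=C)O[C@H]2C(C)(C)O[Si](CC)(CC)CC)c1
F5 | step 9 | beta-hydroxy N-methoxy-N-methylamide from F4 | Brc1ccc(O[Si](C)(C)C(C)(C)C)c([C@@H]2C(C(=O)OC)=C([C@H](C(=O)N(C)OC)[C@H](O)C=C)O[C@H]2C(C)(C)O[Si](CC)(CC)CC)c1
F6 | step 9 | triethylsilyl ether of F5 | Brc1ccc(O[Si](C)(C)C(C)(C)C)c([C@@H]2C(C(=O)OC)=C([C@H](C(=O)N(C)OC)[C@H](O[Si](CC)(CC)CC)C=C)O[C@H]2C(C)(C)O[Si](CC)(CC)CC)c1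
F7 | step 12 | trimethylsilyl ether of 20 | Brc1ccc(O[Si](C)(C)C(C)(C)C)c([C@@H]2C(C(=O)OC)=C([C@H](C(O[Si](C)(C)C)CCc3ccccc3)[C@H](O[Si](CC)(CC)CC)C=C)O[C@H]2C(C)(C)O[Si](CC)(CC)CC)c1
F8 | step 12 | trimethylsilyl ether of 22 | Brc1ccc(O[Si](C)(C)C(C)(C)C)c([C@@H]2C3=C(O[C@H]2C(C)(C)O[Si](CC)(CC)CC)[C@H](C(O[Si](C)(C)C)CCc4ccccc4)[C@H](O[Si](CC)(CC)CC)C=C3OC)c1
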